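**Strategy**

Everything rests on cutting the C1–C8a bond of ring B and joining C1 to C3 instead, which turns the dihydronaphthalene into an aryl cyclopropyl ketone. The feature exploited is that C1 (benzylic to the pendant ring C) and C3 (ester-bearing, next to C4, a masked ketone attached to ring A) are 1,3-related across C2. In one operation Sc(OTf)3 opens the cyclopropane, C8a of ring A captures the C1 cation, ring B closes and C1 is set trans to C2. The precursor is a methyl 1-aroyl-2-aryl-3-(silyloxymethyl)cyclopropane-1-carboxylate with all three hydroxyls as triisopropylsilyl ethers; its one lasting stereocentre, C2 of the target, comes from an amine-catalysed cyclopropanation.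

Key step: step 8

Remarks on the chemistry (one line each):
- Numbering and abbreviations: bicyclic compounds carry the target numbering (C1 aryl-bearing, C2 bearing the one-carbon alcohol, C3 ester-bearing, C4, ring A = C4a–C8a with oxygen at C6, C7 and C8, ring C = pendant aryl); the target is (1S,2R), ring C and CH2OH trans; TIPS = triisopropylsilyl, Ar = 3,5-dimethoxy-4-(TIPS-oxy)phenyl, ArCO = the corresponding benzoyl group.
- Assumption: sinapaldehyde is bought as such; the cyclopropane is drawn as the epimer with the ester cis to Ar, and the epimer at that quaternary carbon, if it forms, is carried along because this carbon becomes trigonal C3 in step 8, whereas the ring carbon bearing the oxygenated arm (C2 of the target) must be R.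
- Design choices: all three hydroxyls travel as TIPS ethers (sturdier than smaller silyl groups toward Sc(OTf)3, toward O-desilylation of the para-silyloxybenzyl cation and toward lactonisation of the primary alcohol onto the neighbouring ester); the C4 oxygen is removed through the enol triflate, so no new stereocentre and no strong base appears next to C2.

**Route**

Step 1
Reactants: 1 sinapaldehyde, (E)-3-(4-hydroxy-3,5-dimethoxyphenyl)prop-2-enal
Product: 2 (E)-3-Ar-prop-2-enal
Conditions: TIPSCl, imidazole, DMAP (cat.), DMF, rt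
Reagents that add atoms: chlorotriisopropylsilane (TIPSCl), CC(C)[Si](Cl)(C(C)C)C(C)C
Why: Imidazole-promoted silyl ether formation at the phenol, which should proceed even with two flanking methoxy groups and leaves the enal untouched.

Step 2
Reactants: 3 syringic acid, 4-hydroxy-3,5-dimethoxybenzoic acid
Product: 5 3,5-dimethoxy-4-(TIPS-oxy)benzoic acid, via silyl ester 4 (not isolated)
Conditions: TIPSCl (2.5 equiv), imidazole, DMF, rt; then K2CO3, MeOH/THF/H2O, rt; dilute HCl to pH 3
Reagents that add atoms: chlorotriisopropylsilane (TIPSCl), CC(C)[Si](Cl)(C(C)C)C(C)C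
Why: Exhaustive silylation followed by selective solvolysis of the silyl ester, which is far more labile than the hindered aryl silyl ether (silyl ether formation, then silyl ester hydrolysis).

Step 3
Reactants: 5 3,5-dimethoxy-4-(TIPS-oxy)benzoic acid
Product: 8 methyl 3-Ar-3-oxopropanoate, via acyl imidazole 6 (not isolated), via acylmalonic acid 7 (not isolated)
Conditions: CDI, THF, rt; then KO2CCH2CO2Me, MgCl2, Et3N, MeCN, rt → 45 °C; 1 M HCl
Reagents that add atoms: potassium methyl malonate (KO2CCH2CO2Me), COC(=O)CC(=O)[O-].[K+]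
Why: Masamune–Brooks decarboxylative Claisen condensation, in which the acyl imidazole C-acylates the magnesium enolate of the malonate half-ester under near-neutral conditions that spare the aryl silyl ether, and the acylmalonic acid loses CO2 on acidification.

Step 4
Reactants: 8 methyl 3-Ar-3-oxopropanoate
Product: 9 methyl 2-bromo-3-Ar-3-oxopropanoate (racemic)
Conditions: NBS, NH4OAc (cat.), Et2O, rt
Reagents that add atoms: N-bromosuccinimide, O=C1CCC(=O)N1Br
Why: Electrophilic α-bromination of the enolised β-keto ester, whose enol is far more reactive toward NBS than the acyl-deactivated arene, so one bromine should enter at C2.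

Step 5
Reactants: 2 (E)-3-Ar-prop-2-enal; 9 methyl 2-bromo-3-Ar-3-oxopropanoate
Product: 10 methyl (1R,2S,3R)-1-ArCO-2-Ar-3-formylcyclopropane-1-carboxylate
Conditions: (S)-2-[diphenyl(trimethylsilyloxy)methyl]pyrrolidine (20 mol%), 2,6-lutidine, CH2Cl2, 0 °C → rt
Reagents that add atoms: none
Why: Michael-initiated ring closure under iminium then enamine catalysis: the diphenyl(silyloxy)methyl group of the (S)-amine shields one face of the s-trans E-iminium ion of 2, so the bromo enolate should add to the open Si face of the β-carbon (ring C2, S), and the enamine then displaces bromide in a 3-exo-tet closure that places the formyl group trans to Ar (ring C3, R), the configuration at the quaternary C1 being of no consequence.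

Step 6
Reactants: 10 methyl (1R,2S,3R)-1-ArCO-2-Ar-3-formylcyclopropane-1-carboxylate
Product: 11 methyl (1R,2S,3R)-1-ArCO-2-Ar-3-(hydroxymethyl)cyclopropane-1-carboxylate
Conditions: NaBH4, THF/MeOH, −40 °C; aq. NH4Cl
Reagents that add atoms: none
Why: Chemoselective borohydride reduction, since at low temperature the aldehyde should be reduced much faster than the hindered, electron-rich aryl ketone while the ester is inert and no stereocentre is touched.

Step 7
Reactants: 11 methyl (1R,2S,3R)-1-ArCO-2-Ar-3-(hydroxymethyl)cyclopropane-1-carboxylate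
Product: 12 methyl (1R,2S,3R)-1-ArCO-2-Ar-3-[(TIPS-oxy)methyl]cyclopropane-1-carboxylate
Conditions: TIPSOTf, 2,6-lutidine, CH2Cl2, −78 → 0 °C
Reagents that add atoms: triisopropylsilyl triflate (TIPSOTf), CC(C)[Si](OS(=O)(=O)C(F)(F)F)(C(C)C)C(C)C
Why: Silylation of the primary alcohol with a silyl triflate and a hindered pyridine base, fast enough at low temperature to cap the alcohol before it can add to the cis carbonyl group, the keto ester having no enolisable hydrogen.

Step 8
Reactants: 12 methyl (1R,2S,3R)-1-ArCO-2-Ar-3-[(TIPS-oxy)methyl]cyclopropane-1-carboxylate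
Product: 13 methyl (1S,2R)-1-Ar-4-hydroxy-6,8-dimethoxy-7-(TIPS-oxy)-2-[(TIPS-oxy)methyl]-1,2-dihydronaphthalene-3-carboxylate (enol of the trans 4-oxotetralin-3-carboxylate)
Conditions: Sc(OTf)3 (15 mol%), 4 Å MS, CH2Cl2, 0 °C → rt
Reagents that add atoms: none
Why: Sc(OTf)3 should chelate the keto ester of 12 and break the cyclopropane bond between the quaternary carbon and the aryl-bearing carbon (C3–C1 in target numbering), giving a scandium enolate and a C1 cation stabilised by the para-silyloxy ring C, which C8a of ring A then attacks before proton loss restores ring A. The closest known reaction type is the Lewis-acid ring opening and Friedel–Crafts closure of 2-aryl cyclopropyl aryl ketones to 4-aryl-1-tetralones (formal homo-Nazarov cyclisation). Ring B closes in a six-membered mode, 6-exo-trig with respect to the quinone-methide-like C1=C1′ bond of the cation. C1 is set by substrate control from C2: closure should go through the half-chair in which ring C and the CH2OTIPS group are anti (both pseudo-axial, clear of the C3 ester and the C8 methoxy group), giving the 1,2-trans (1S,2R) isomer, while C2 itself is neither ionised nor enolised. The step needs C-attack by ring A to prevail over O-attack by the enolate (Cloke–Wilson dihydrofuran), which is secured because the benzylic C–O bond of such a dihydrofuran re-ionises under the Lewis acid whereas the C–C closure is final; the two ortho positions of ring A are equivalent, each ortho and para to a methoxy group, and both epimers at the quaternary carbon give the same cation.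

Step 9
Reactants: 13 methyl (1S,2R)-1-Ar-4-hydroxy-6,8-dimethoxy-7-(TIPS-oxy)-2-[(TIPS-oxy)methyl]-1,2-dihydronaphthalene-3-carboxylate
Product: 15 methyl (1S,2R)-1-Ar-6,8-dimethoxy-7-(TIPS-oxy)-2-[(TIPS-oxy)methyl]-4-(trifluoromethylsulfonyloxy)-1,2-dihydronaphthalene-3-carboxylate, via sodium enolate 14 (not isolated)
Conditions: NaH, THF, 0 °C; then PhNTf2, 0 °C → rt
Reagents that add atoms: N-phenylbis(trifluoromethanesulfonimide) (PhNTf2), O=S(=O)(N(c1ccccc1)S(=O)(=O)C(F)(F)F)C(F)(F)F
Why: O-sulfonylation of the stabilised β-keto ester enolate (enol triflate formation), in which C3 stays trigonal and the C1 and C2 stereocentres are not touched.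

Step 10
Reactants: 15 methyl (1S,2R)-1-Ar-6,8-dimethoxy-7-(TIPS-oxy)-2-[(TIPS-oxy)methyl]-4-(trifluoromethylsulfonyloxy)-1,2-dihydronaphthalene-3-carboxylate
Product: 16 methyl (1S,2R)-1-Ar-6,8-dimethoxy-7-(TIPS-oxy)-2-[(TIPS-oxy)methyl]-1,2-dihydronaphthalene-3-carboxylate
Conditions: Pd(OAc)2 (5 mol%), PPh3, HCO2H, Et3N, DMF, 60 °C
Reagents that add atoms: none
Why: Palladium-catalysed formate reduction of a vinyl triflate (oxidative addition of zerovalent palladium, formate exchange, loss of CO2, C–H reductive elimination), which should leave the C3=C4 enoate without any base strong enough to move the alkene or touch C2.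

Step 11
Reactants: 16 methyl (1S,2R)-1-Ar-6,8-dimethoxy-7-(TIPS-oxy)-2-[(TIPS-oxy)methyl]-1,2-dihydronaphthalene-3-carboxylate
Product: 17 methyl (1S,2R)-7-hydroxy-1-(4-hydroxy-3,5-dimethoxyphenyl)-2-(hydroxymethyl)-6,8-dimethoxy-1,2-dihydronaphthalene-3-carboxylate (target)
Conditions: TBAF, AcOH (1:1), THF, 0 °C → rt
Reagents that add atoms: none
Why: Fluoride-induced cleavage of the two aryl and one primary alkyl silyl ethers, buffered by acetic acid so that neither a phenoxide nor an alkoxide should persist to lactonise onto the conjugated ester, with no stereocentre involved.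

**Compound list**

1 | sinapaldehyde, (E)-3-(4-hydroxy-3,5-dimethoxyphenyl)prop-2-enal | COc1cc(/C=C/C=O)cc(OC)c1O | starting material
2 | (E)-3-[3,5-dimethoxy-4-(triisopropylsilyloxy)phenyl]prop-2-enal | COc1cc(/C=C/C=O)cc(OC)c1O[Si](C(C)C)(C(C)C)C(C)C | intermediate
3 | syringic acid, 4-hydroxy-3,5-dimethoxybenzoic acid | COc1cc(C(=O)O)cc(OC)c1O | starting material
4 | triisopropylsilyl 3,5-dimethoxy-4-(triisopropylsilyloxy)benzoate (formed in the flask) | COc1cc(C(=O)O[Si](C(C)C)(C(C)C)C(C)C)cc(OC)c1O[Si](C(C)C)(C(C)C)C(C)C | intermediate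
5 | 3,5-dimethoxy-4-(triisopropylsilyloxy)benzoic acid | COc1cc(C(=O)O)cc(OC)c1O[Si](C(C)C)(C(C)C)C(C)C | intermediate
6 | 1-[3,5-dimethoxy-4-(triisopropylsilyloxy)benzoyl]imidazole (formed in the flask) | COc1cc(C(=O)n2ccnc2)cc(OC)c1O[Si](C(C)C)(C(C)C)C(C)C | intermediate
7 | 2-[3,5-dimethoxy-4-(triisopropylsilyloxy)benzoyl]-3-methoxy-3-oxopropanoic acid (formed in the flask as its magnesium salt) | COC(=O)C(C(=O)O)C(=O)c1cc(OC)c(O[Si](C(C)C)(C(C)C)C(C)C)c(OC)c1 | intermediate
8 | methyl 3-[3,5-dimethoxy-4-(triisopropylsilyloxy)phenyl]-3-oxopropanoate | COC(=O)CC(=O)c1cc(OC)c(O[Si](C(C)C)(C(C)C)C(C)C)c(OC)c1 | intermediate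
9 | methyl 2-bromo-3-[3,5-dimethoxy-4-(triisopropylsilyloxy)phenyl]-3-oxopropanoate (racemic) | COC(=O)C(Br)C(=O)c1cc(OC)c(O[Si](C(C)C)(C(C)C)C(C)C)c(OC)c1 | intermediate
10 | methyl (1R,2S,3R)-1-[3,5-dimethoxy-4-(triisopropylsilyloxy)benzoyl]-2-[3,5-dimethoxy-4-(triisopropylsilyloxy)phenyl]-3-formylcyclopropane-1-carboxylate | COC(=O)[C@]1(C(=O)c2cc(OC)c(O[Si](C(C)C)(C(C)C)C(C)C)c(OC)c2)[C@H](c2cc(OC)c(O[Si](C(C)C)(C(C)C)C(C)C)c(OC)c2)[C@H]1C=O | intermediate
11 | methyl (1R,2S,3R)-1-[3,5-dimethoxy-4-(triisopropylsilyloxy)benzoyl]-2-[3,5-dimethoxy-4-(triisopropylsilyloxy)phenyl]-3-(hydroxymethyl)cyclopropane-1-carboxylate | COC(=O)[C@]1(C(=O)c2cc(OC)c(O[Si](C(C)C)(C(C)C)C(C)C)c(OC)c2)[C@H](c2cc(OC)c(O[Si](C(C)C)(C(C)C)C(C)C)c(OC)c2)[C@H]1CO | intermediate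
12 | methyl (1R,2S,3R)-1-[3,5-dimethoxy-4-(triisopropylsilyloxy)benzoyl]-2-[3,5-dimethoxy-4-(triisopropylsilyloxy)phenyl]-3-[(triisopropylsilyloxy)methyl]cyclopropane-1-carboxylate | COC(=O)[C@]1(C(=O)c2cc(OC)c(O[Si](C(C)C)(C(C)C)C(C)C)c(OC)c2)[C@H](c2cc(OC)c(O[Si](C(C)C)(C(C)C)C(C)C)c(OC)c2)[C@H]1CO[Si](C(C)C)(C(C)C)C(C)C | intermediate
13 | methyl (1S,2R)-1-[3,5-dimethoxy-4-(triisopropylsilyloxy)phenyl]-4-hydroxy-6,8-dimethoxy-7-(triisopropylsilyloxy)-2-[(triisopropylsilyloxy)methyl]-1,2-dihydronaphthalene-3-carboxylate (enol of the 4-oxotetralin; target numbering) | COC(=O)C1=C(O)c2cc(OC)c(O[Si](C(C)C)(C(C)C)C(C)C)c(OC)c2[C@H](c2cc(OC)c(O[Si](C(C)C)(C(C)C)C(C)C)c(OC)c2)[C@H]1CO[Si](C(C)C)(C(C)C)C(C)C | intermediate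
14 | sodium enolate of 13 (formed in the flask) | COC(=O)C1=C([O-])c2cc(OC)c(O[Si](C(C)C)(C(C)C)C(C)C)c(OC)c2[C@H](c2cc(OC)c(O[Si](C(C)C)(C(C)C)C(C)C)c(OC)c2)[C@H]1CO[Si](C(C)C)(C(C)C)C(C)C.[Na+] | intermediate
15 | methyl (1S,2R)-1-[3,5-dimethoxy-4-(triisopropylsilyloxy)phenyl]-6,8-dimethoxy-7-(triisopropylsilyloxy)-2-[(triisopropylsilyloxy)methyl]-4-(trifluoromethylsulfonyloxy)-1,2-dihydronaphthalene-3-carboxylate | COC(=O)C1=C(OS(=O)(=O)C(F)(F)F)c2cc(OC)c(O[Si](C(C)C)(C(C)C)C(C)C)c(OC)c2[C@H](c2cc(OC)c(O[Si](C(C)C)(C(C)C)C(C)C)c(OC)c2)[C@H]1CO[Si](C(C)C)(C(C)C)C(C)C | intermediate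
16 | methyl (1S,2R)-1-[3,5-dimethoxy-4-(triisopropylsilyloxy)phenyl]-6,8-dimethoxy-7-(triisopropylsilyloxy)-2-[(triisopropylsilyloxy)methyl]-1,2-dihydronaphthalene-3-carboxylate | COC(=O)C1=Cc2cc(OC)c(O[Si](C(C)C)(C(C)C)C(C)C)c(OC)c2[C@H](c2cc(OC)c(O[Si](C(C)C)(C(C)C)C(C)C)c(OC)c2)[C@H]1CO[Si](C(C)C)(C(C)C)C(C)C | intermediate
17 | methyl (1S,2R)-7-hydroxy-1-(4-hydroxy-3,5-dimethoxyphenyl)-2-(hydroxymethyl)-6,8-dimethoxy-1,2-dihydronaphthalene-3-carboxylate (CNP0143100.1) | COC(=O)C1=Cc2cc(OC)c(O)c(OC)c2[C@H](c2cc(OC)c(O)c(OC)c2)[C@H]1CO | target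

**Step count and risks**

Total steps: 11. Longest linear sequence: 10 (steps 2 to 11, from syringic acid).

Steps most likely to fail:

1. Step 8. What may go wrong: the enolate oxygen may capture the C1 cation faster than ring A does (O-cyclisation), the cation may lose the C2 proton and so erase the only carried stereocentre, or ring A, held next to the chelated ketone, may be too electron-poor to close. Fallback, setting out from 12 and coming back at 16: the ketone is removed before ionisation. NaBH4 in MeOH/THF at 0 °C should reduce the aryl ketone of 12 to the carbinol methyl (1R,2S,3R)-1-[Ar(hydroxy)methyl]-2-Ar-3-[(TIPS-oxy)methyl]cyclopropane-1-carboxylate F1 (both carbinol epimers serve). BF3·OEt2 in CH2Cl2 at −40 °C should then ionise the electron-rich benzylic alcohol. The cyclopropylcarbinyl cation opens toward the Ar-bearing carbon to the homoallylic C1 cation with the C3=C4 bond already in place and ring A cis to C2, the usual geometry of an α-substituted cinnamate, and ring A closes on C1 anti to the CH2OTIPS group. This is the known acid-mediated passage from aryl (2-arylcyclopropyl) carbinols to 1-aryl-1,2-dihydronaphthalenes (cyclopropylcarbinyl–homoallyl rearrangement with Friedel–Crafts capture). No enolate oxygen competes, ring A is far less deactivated, and the product is 16 itself, so steps 9 and 10 fall away.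

2. Step 5. What may go wrong: N-alkylation of the amine catalyst by the bromo keto ester, O- instead of C-alkylation after the conjugate addition, or reversal of the conjugate addition with loss of enantioselectivity. Fallback, setting out from 2 and 8 and coming back at 10: the halogen is taken out of the enantio-determining event. The same (S)-amine with benzoic acid as co-catalyst adds the unbrominated keto ester 8 to enal 2, a well-known conjugate addition of 1,3-dicarbonyl compounds to enals. This should give methyl (3R)-2-ArCO-3-Ar-5-oxopentanoate F2 (C2 epimers, in equilibrium with its cyclic hemiacetal). NBS then brominates the doubly activated C2 to methyl (3S)-2-bromo-2-ArCO-3-Ar-5-oxopentanoate F3. Pyrrolidine (cat.) and 2,6-lutidine in CH2Cl2 close the three-membered ring through the aldehyde enamine (3-exo-tet, formyl trans to Ar) to give 10.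

3. Step 6. What may go wrong: incomplete discrimination between aldehyde and ketone by the hydride, and closure of the new alcohol onto a cis carbonyl group (hemiketal or lactone) before step 7 can cap it. Fallback, setting out from 2 and coming back at 12: the ketone is brought in only after the alcohol is protected. Under the conditions of step 5, 2 and commercial dimethyl bromomalonate should give dimethyl (2S,3R)-2-Ar-3-formylcyclopropane-1,1-dicarboxylate F4. NaBH4 gives dimethyl (2S,3R)-2-Ar-3-(hydroxymethyl)cyclopropane-1,1-dicarboxylate F5 with no ketone present, and TIPSOTf/2,6-lutidine at once gives dimethyl (2S,3R)-2-Ar-3-[(TIPS-oxy)methyl]cyclopropane-1,1-dicarboxylate F6. (4-Bromo-2,6-dimethoxyphenoxy)triisopropylsilane F7, made from commercial 4-bromo-2,6-dimethoxyphenol with TIPSCl and imidazole, is lithiated with n-BuLi in THF at −78 °C to [3,5-dimethoxy-4-(TIPS-oxy)phenyl]lithium F8. One equivalent of F8 is added to F6 at −78 °C; the lithium hemiketal, chelated by the second ester, should hold until the quench, so addition stops at the ketone and gives 12 or its epimer at the quaternary carbon, both of which serve.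

Further compounds
F1 | step 8 | methyl (1R,2S,3R)-1-{[3,5-dimethoxy-4-(triisopropylsilyloxy)phenyl](hydroxy)methyl}-2-[3,5-dimethoxy-4-(triisopropylsilyloxy)phenyl]-3-[(triisopropylsilyloxy)methyl]cyclopropane-1-carboxylate (carbinol epimers) | COC(=O)[C@]1(C(O)c2cc(OC)c(O[Si](C(C)C)(C(C)C)C(C)C)c(OC)c2)[C@H](c2cc(OC)c(O[Si](C(C)C)(C(C)C)C(C)C)c(OC)c2)[C@H]1CO[Si](C(C)C)(C(C)C)C(C)C
F2 | step 5 | methyl (3R)-2-[3,5-dimethoxy-4-(triisopropylsilyloxy)benzoyl]-3-[3,5-dimethoxy-4-(triisopropylsilyloxy)phenyl]-5-oxopentanoate (C2 epimers) | COC(=O)C(C(=O)c1cc(OC)c(O[Si](C(C)C)(C(C)C)C(C)C)c(OC)c1)[C@H](c1cc(OC)c(O[Si](C(C)C)(C(C)C)C(C)C)c(OC)c1)CC=O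
F3 | step 5 | methyl (3S)-2-bromo-2-[3,5-dimethoxy-4-(triisopropylsilyloxy)benzoyl]-3-[3,5-dimethoxy-4-(triisopropylsilyloxy)phenyl]-5-oxopentanoate (C2 epimers) | COC(=O)C(Br)(C(=O)c1cc(OC)c(O[Si](C(C)C)(C(C)C)C(C)C)c(OC)c1)[C@H](c1cc(OC)c(O[Si](C(C)C)(C(C)C)C(C)C)c(OC)c1)CC=O
F4 | step 6 | dimethyl (2S,3R)-2-[3,5-dimethoxy-4-(triisopropylsilyloxy)phenyl]-3-formylcyclopropane-1,1-dicarboxylate | COC(=O)C1(C(=O)OC)[C@H](c2cc(OC)c(O[Si](C(C)C)(C(C)C)C(C)C)c(OC)c2)[C@H]1C=O
F5 | step 6 | dimethyl (2S,3R)-2-[3,5-dimethoxy-4-(triisopropylsilyloxy)phenyl]-3-(hydroxymethyl)cyclopropane-1,1-dicarboxylate | COC(=O)C1(C(=O)OC)[C@H](c2cc(OC)c(O[Si](C(C)C)(C(C)C)C(C)C)c(OC)c2)[C@H]1CO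
F6 | step 6 | dimethyl (2S,3R)-2-[3,5-dimethoxy-4-(triisopropylsilyloxy)phenyl]-3-[(triisopropylsilyloxy)methyl]cyclopropane-1,1-dicarboxylate | COC(=O)C1(C(=O)OC)[C@H](c2cc(OC)c(O[Si](C(C)C)(C(C)C)C(C)C)c(OC)c2)[C@H]1CO[Si](C(C)C)(C(C)C)C(C)C
F7 | step 6 | (4-bromo-2,6-dimethoxyphenoxy)triisopropylsilane | COc1cc(Br)cc(OC)c1O[Si](C(C)C)(C(C)C)C(C)C
F8 | step 6 | [3,5-dimethoxy-4-(triisopropylsilyloxy)phenyl]lithium | [Li]c1cc(OC)c(O[Si](C(C)C)(C(C)C)C(C)C)c(OC)c1
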